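C3 and C3′ are the α-carbons of the two aryl-lactone carbonyls C2 and C2′, so the target is a hidden 2,3-disubstituted succinate. The route rests on making C3–C3′ between two enantiopure 4-arylchroman-2-ones of opposite polarity. The half whose ring A′ is fully substituted serves as 3′-bromide, the source of an electrophilic α-acyl radical. The 5,7-dioxygenated half serves as nucleophilic silyl ketene acetal. One photoredox radical–polar crossover joins them with built-in cross-selectivity. C4 and C4′ come from asymmetric 1,4-arylation of coumarins. Their pseudo-axial aryl rings steer carbon–carbon bond formation trans, so the 3,4-cis and 3′,4′-cis relations are set afterwards by kinetic protonation of the bis-enolate.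

Key step: step 7

Assumption: locants follow chroman-2-one numbering (unprimed = 5,7-dioxygenated half, primed = 5,6,7,8-tetraoxygenated half); the SMILES is read as (3S,4R,3′S,4′R), i.e. 3,4-cis and 3′,4′-cis; (R)-SEGPHOS is written as the ligand antipode expected to give 4R, and the other antipode is taken if the sense proves opposite.

Step 1
Reactants: 1 5,7-dimethoxycoumarin; 2 4-methoxyphenylboronic acid
Product: 3 (4R)-5,7-dimethoxy-4-(4-methoxyphenyl)chroman-2-one
Conditions: Rh(acac)(C2H4)2 (3 mol %), (R)-SEGPHOS (3.3 mol %), 2 (excess), dioxane/H2O 10:1, 60 °C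
Reagents that add atoms: none
Why: In this rhodium-catalysed asymmetric 1,4-addition of an arylboronic acid to a coumarin (Hayashi–Miyaura reaction), the aryl-rhodium species held by the C2-symmetric bisphosphine inserts one enantioface of C3=C4 and hydrolysis of the oxa-π-allyl rhodium frees the lactone, so the ligand sets C4 as R.

Step 2
Reactants: 3 (4R)-5,7-dimethoxy-4-(4-methoxyphenyl)chroman-2-one
Product: 5 (4R)-2-(tert-butyldimethylsilyloxy)-5,7-dimethoxy-4-(4-methoxyphenyl)-4H-chromene, via lithium enolate 4 (not isolated)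
Conditions: LiHMDS (1.1 equiv), THF, −78 °C; TBSOTf (1.2 equiv), −78 → 0 °C; non-aqueous work-up (pentane, filtration), used crude
Reagents that add atoms: tert-butyldimethylsilyl trifluoromethanesulfonate, CC(C)(C)[Si](C)(C)OS(=O)(=O)C(F)(F)F
Why: Kinetic deprotonation at C3 and O-silylation of the lithium enolate by the hard silyl triflate (ketene silyl acetal formation) leave C4 untouched and create no stereocentre.

Step 3
Reactants: 6 1,2,3,4-tetramethoxybenzene
Product: 9 2,3,4,5-tetramethoxyphenol, via aryllithium 7 (not isolated), via dimethyl arylboronate 8 (not isolated)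
Conditions: n-BuLi (1.1 equiv), TMEDA, THF, 0 °C; B(OMe)3, −78 °C → rt; H2O2 (30 %), aq NaOH, 0 °C
Reagents that add atoms: hydrogen peroxide, OO
Why: Directed ortho-lithiation next to a terminal methoxy group (the two free positions are equivalent), borylation and oxidative 1,2-migration (lithiation–borylation–oxidation) install the fifth oxygen, and no stereocentre is formed.

Step 4
Reactants: 9 2,3,4,5-tetramethoxyphenol; 10 ethyl propiolate
Product: 11 5,6,7,8-tetramethoxycoumarin
Conditions: Pd(OAc)2 (5 mol %), NaOAc (10 mol %), HCO2H, 25 °C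
Reagents that add atoms: none
Why: Palladium-catalysed hydroarylation of the alkynoate by the only free ring position, ortho to the hydroxyl group, gives the (Z)-cinnamate that lactonises at once (coumarin synthesis from a phenol and a propiolate), and no stereocentre is formed.

Step 5
Reactants: 11 5,6,7,8-tetramethoxycoumarin; 2 4-methoxyphenylboronic acid
Product: 12 (4R)-5,6,7,8-tetramethoxy-4-(4-methoxyphenyl)chroman-2-one
Conditions: Rh(acac)(C2H4)2 (3 mol %), (R)-SEGPHOS (3.3 mol %), 2 (excess), dioxane/H2O 10:1, 60 °C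
Reagents that add atoms: none
Why: The same ligand-controlled rhodium-catalysed asymmetric 1,4-arylation (Hayashi–Miyaura reaction) as in step 1 sets C4′ as R.

Step 6
Reactants: 12 (4R)-5,6,7,8-tetramethoxy-4-(4-methoxyphenyl)chroman-2-one
Product: 14 (3S,4R)-3-bromo-5,6,7,8-tetramethoxy-4-(4-methoxyphenyl)chroman-2-one (3,4-trans), via lithium enolate 13 (not isolated)
Conditions: LiHMDS (1.05 equiv), THF, −78 °C; BrCl2C–CCl2Br (1.1 equiv), −78 °C
Reagents that add atoms: 1,2-dibromo-1,1,2,2-tetrachloroethane, BrC(Cl)(Cl)C(Cl)(Cl)Br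
Why: Electrophilic α-bromination of the lactone enolate takes place on the face opposite to the pseudo-axial 4′-aryl ring (trans), ring A′ offers no free position that could compete, and the C3′ configuration is of no consequence because it is lost in step 7.

Step 7
Reactants: 5 (4R)-2-(tert-butyldimethylsilyloxy)-5,7-dimethoxy-4-(4-methoxyphenyl)-4H-chromene; 14 (3S,4R)-3-bromo-5,6,7,8-tetramethoxy-4-(4-methoxyphenyl)chroman-2-one
Product: 15 (3R,4R,3′R,4′R)-5,5′,6′,7,7′,8′-hexamethoxy-4,4′-bis(4-methoxyphenyl)-3,3′-bichromane-2,2′-dione (3,4-trans/3′,4′-trans)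
Conditions: fac-Ir(ppy)3 (1 mol %), 5 (1.5 equiv), MeCN/CH2Cl2, 4 Å MS, blue LEDs (450 nm), 20 °C, argon
Reagents that add atoms: none
Why: Excited fac-Ir(ppy)3 reduces the C3′–Br bond of 14 to bromide and the electrophilic α-acyl radical at C3′, which adds to the electron-rich C3 of ketene acetal 5; the resulting α,α-dioxy radical is oxidised by Ir(IV) (or by 14 in a chain) to a silyloxycarbenium ion that gives up its silyl group to bromide and restores lactone carbonyl C2. The closest known reaction type is the visible-light photoredox α-alkylation of silyl enol ethers and ketene silyl acetals with α-bromocarbonyl compounds to 1,4-dicarbonyl compounds (radical–polar crossover). No ring is closed. C3 and C3′ are each controlled by the neighbouring 4-aryl ring, which the peri methoxy group at C5 or C5′ holds pseudo-axial so that only the opposite face is open, and the 3R,3′R (trans/trans) isomer is therefore expected; any other C3/C3′ isomer is carried on, since step 8 erases both centres. The step needs cross- over homo-coupling and attack at C3 rather than at the polyalkoxyarenes. These are secured by the polarity match between electrophilic radical and nucleophilic alkene, by the low stationary radical concentration and by the absence of any oxidant strong enough to touch rings A and A′.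

Step 8
Reactants: 15 (3R,4R,3′R,4′R)-5,5′,6′,7,7′,8′-hexamethoxy-4,4′-bis(4-methoxyphenyl)-3,3′-bichromane-2,2′-dione
Product: 17 (3S,4R,3′S,4′R)-5,5′,6′,7,7′,8′-hexamethoxy-4,4′-bis(4-methoxyphenyl)-3,3′-bichromane-2,2′-dione (3,4-cis/3′,4′-cis), via dilithium bis-enolate 16 (not isolated)
Conditions: LDA (3 equiv), THF, −78 → −40 °C; recooled and cannulated into AcOH/THF, −78 °C
Reagents that add atoms: none
Why: Double deprotonation flattens C3 and C3′, and irreversible low-temperature protonation (kinetic protonation of a lactone enolate, a contra-thermodynamic epimerisation) should deliver each proton to the face opposite to the adjacent pseudo-axial aryl ring, which places the C3–C3′ bond cis to both aryl rings and gives 3S,3′S under control of the untouched 4R and 4′R centres.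

Step 9
Reactants: 17 (3S,4R,3′S,4′R)-5,5′,6′,7,7′,8′-hexamethoxy-4,4′-bis(4-methoxyphenyl)-3,3′-bichromane-2,2′-dione
Product: 18 CNP0064734.1, (3S,4R,3′S,4′R)-5,5′,6′,7,7′,8′-hexahydroxy-4,4′-bis(4-hydroxyphenyl)-3,3′-bichromane-2,2′-dione
Conditions: BBr3 (16 equiv), CH2Cl2, −78 → 0 °C, argon; degassed H2O, 0 °C; reversed-phase purification under argon
Reagents that add atoms: none
Why: Boron tribromide cleaves all eight aryl methyl ethers by bromide attack on the boron-activated methyl groups (Lewis-acid ether cleavage), the aryl lactones survive or re-close on hydrolysis, and without base at low temperature the four stereocentres should be kept.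

Compound list
1 | 5,7-dimethoxycoumarin | O=C1C=Cc2c(OC)cc(OC)cc2O1 | starting material
2 | 4-methoxyphenylboronic acid | COc1ccc(cc1)B(O)O | starting material
3 | (4R)-5,7-dimethoxy-4-(4-methoxyphenyl)chroman-2-one | O=C1Oc2cc(OC)cc(OC)c2[C@@H](c2ccc(OC)cc2)C1 | intermediate
4 | lithium enolate of 3 (4R) | [Li+].[O-]C1=C[C@H](c2ccc(OC)cc2)c2c(OC)cc(OC)cc2O1 | intermediate
5 | (4R)-2-(tert-butyldimethylsilyloxy)-5,7-dimethoxy-4-(4-methoxyphenyl)-4H-chromene | CC(C)(C)[Si](C)(C)OC1=C[C@H](c2ccc(OC)cc2)c2c(OC)cc(OC)cc2O1 | intermediate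
6 | 1,2,3,4-tetramethoxybenzene | COc1ccc(OC)c(OC)c1OC | starting material
7 | (2,3,4,5-tetramethoxyphenyl)lithium | [Li]c1cc(OC)c(OC)c(OC)c1OC | intermediate
8 | dimethyl (2,3,4,5-tetramethoxyphenyl)boronate | COB(OC)c1cc(OC)c(OC)c(OC)c1OC | intermediate
9 | 2,3,4,5-tetramethoxyphenol | Oc1cc(OC)c(OC)c(OC)c1OC | intermediate
10 | ethyl propiolate | C#CC(=O)OCC | starting material
11 | 5,6,7,8-tetramethoxycoumarin | O=C1C=Cc2c(OC)c(OC)c(OC)c(OC)c2O1 | intermediate
12 | (4R)-5,6,7,8-tetramethoxy-4-(4-methoxyphenyl)chroman-2-one | O=C1Oc2c(OC)c(OC)c(OC)c(OC)c2[C@@H](c2ccc(OC)cc2)C1 | intermediate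
13 | lithium enolate of 12 (4R) | [Li+].[O-]C1=C[C@H](c2ccc(OC)cc2)c2c(OC)c(OC)c(OC)c(OC)c2O1 | intermediate
14 | (3S,4R)-3-bromo-5,6,7,8-tetramethoxy-4-(4-methoxyphenyl)chroman-2-one (trans) | O=C1Oc2c(OC)c(OC)c(OC)c(OC)c2[C@@H](c2ccc(OC)cc2)[C@@H]1Br | intermediate
15 | (3R,4R,3′R,4′R)-5,5′,6′,7,7′,8′-hexamethoxy-4,4′-bis(4-methoxyphenyl)-3,3′-bichromane-2,2′-dione (trans/trans) | O=C1Oc2cc(OC)cc(OC)c2[C@@H](c2ccc(OC)cc2)[C@@H]1[C@@H]1C(=O)Oc2c(OC)c(OC)c(OC)c(OC)c2[C@H]1c1ccc(OC)cc1 | intermediate
16 | dilithium bis-enolate of 15 (4R,4′R; C3 and C3′ planar) | [Li+].[Li+].[O-]C1=C(C2=C([O-])Oc3c(OC)c(OC)c(OC)c(OC)c3[C@H]2c2ccc(OC)cc2)[C@H](c2ccc(OC)cc2)c2c(OC)cc(OC)cc2O1 | intermediate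
17 | (3S,4R,3′S,4′R)-5,5′,6′,7,7′,8′-hexamethoxy-4,4′-bis(4-methoxyphenyl)-3,3′-bichromane-2,2′-dione (cis/cis) | O=C1Oc2cc(OC)cc(OC)c2[C@@H](c2ccc(OC)cc2)[C@H]1[C@H]1C(=O)Oc2c(OC)c(OC)c(OC)c(OC)c2[C@H]1c1ccc(OC)cc1 | intermediate
18 | CNP0064734.1, (3S,4R,3′S,4′R)-5,5′,6′,7,7′,8′-hexahydroxy-4,4′-bis(4-hydroxyphenyl)-3,3′-bichromane-2,2′-dione | O=C1Oc2cc(O)cc(O)c2[C@@H](c2ccc(O)cc2)[C@H]1[C@H]1C(=O)Oc2c(O)c(O)c(O)c(O)c2[C@H]1c1ccc(O)cc1 | target

Total step count: 9. Longest linear sequence: 7 (steps 3, 4, 5, 6, 7, 8, 9).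

Steps most likely to fail

Step 8.
- What may go wrong: the second deprotonation next to an existing enolate may stay incomplete. The aryl-lactone enolates may open to ketene/phenoxide pairs. Proton delivery may lose its facial bias because the twisted neighbouring ring crowds the nominally open face, or because amine-bound protons return on warming.
- Fallback, from 15 back to 17: bis-enolate 16 is not protonated but oxidised with iodine (THF, −78 °C) to the tetrasubstituted alkene (3E,4R,4′R)-5,5′,6′,7,7′,8′-hexamethoxy-4,4′-bis(4-methoxyphenyl)-3,3′-bichromanylidene-2,2′-dione F1, in which both 4-aryl rings stand on the same face. Heterogeneous hydrogenation (H2, Pd/C, EtOAc) then adds both hydrogens syn from the free face and should give 17, so C3 and C3′ are set by hydrogenation instead of protonation.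

Step 7.
- What may go wrong: the hindered C3′ radical may add too slowly. Hydrogen abstraction (reductive debromination), a 1,2-aryl shift from C4′ to C3′, or acid-induced hydrolysis of the ketene acetal may then take over.
- Fallback, from 3 and 12 back to 15: both lactones are deprotonated separately with LiHMDS to enolates 4 (threefold excess) and 13. The solutions are combined at −78 °C and oxidised with copper(II) 2-ethylhexanoate (oxidative enolate heterocoupling). Cross-selectivity then rests on stoichiometry alone, and the homodimer of 3 is removed by chromatography. This fallback makes no compound outside the list (F0).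

Step 9.
- What may go wrong: transient opening of the lactones to acyl bromides may allow enolisation and drift of C3/C3′ towards the trans series. The tetrahydroxylated ring A′ may be oxidised by air during work-up.
- Fallback, from 15 back to 18, moves the harsh ether cleavage in front of the stereochemical correction:
  - 15 is demethylated with BBr3 to the 3,4-trans/3′,4′-trans octaphenol F2.
  - F2 is benzylated (BnBr, K2CO3, DMF) to the trans/trans octabenzyl ether F3.
  - F3 is converted with LDA into its dilithium bis-enolate F4.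
  - F4 is quenched into AcOH/THF at −78 °C to give the cis/cis octabenzyl ether F5.
  - Neutral hydrogenolysis of F5 (H2, Pd/C, THF/EtOAc, argon work-up) releases 18.

Further compounds
F1 | step 8 | (3E,4R,4′R)-5,5′,6′,7,7′,8′-hexamethoxy-4,4′-bis(4-methoxyphenyl)-3,3′-bichromanylidene-2,2′-dione | O=C1Oc2cc(OC)cc(OC)c2[C@@H](c2ccc(OC)cc2)/C1=C1\C(=O)Oc2c(OC)c(OC)c(OC)c(OC)c2[C@H]1c1ccc(OC)cc1
F0 | step 7 | none | none
F2 | step 9 | (3R,4R,3′R,4′R)-5,5′,6′,7,7′,8′-hexahydroxy-4,4′-bis(4-hydroxyphenyl)-3,3′-bichromane-2,2′-dione (trans/trans octaphenol) | O=C1Oc2cc(O)cc(O)c2[C@@H](c2ccc(O)cc2)[C@@H]1[C@@H]1C(=O)Oc2c(O)c(O)c(O)c(O)c2[C@H]1c1ccc(O)cc1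
F3 | step 9 | octabenzyl ether of F2 (3R,4R,3′R,4′R) | O=C1Oc2cc(OCc3ccccc3)cc(OCc3ccccc3)c2[C@@H](c2ccc(OCc3ccccc3)cc2)[C@@H]1[C@@H]1C(=O)Oc2c(OCc3ccccc3)c(OCc3ccccc3)c(OCc3ccccc3)c(OCc3ccccc3)c2[C@H]1c1ccc(OCc2ccccc2)cc1
F4 | step 9 | dilithium bis-enolate of F3 (4R,4′R) | [Li+].[Li+].[O-]C1=C(C2=C([O-])Oc3c(OCc4ccccc4)c(OCc4ccccc4)c(OCc4ccccc4)c(OCc4ccccc4)c3[C@H]2c2ccc(OCc3ccccc3)cc2)[C@H](c2ccc(OCc3ccccc3)cc2)c2c(OCc3ccccc3)cc(OCc3ccccc3)cc2O1
F5 | step 9 | octabenzyl ether of 18 (3S,4R,3′S,4′R) | O=C1Oc2cc(OCc3ccccc3)cc(OCc3ccccc3)c2[C@@H](c2ccc(OCc3ccccc3)cc2)[C@H]1[C@H]1C(=O)Oc2c(OCc3ccccc3)c(OCc3ccccc3)c(OCc3ccccc3)c(OCc3ccccc3)c2[C@H]1c1ccc(OCc2ccccc2)cc1
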